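## Retrosynthetic overview
1. Ester C–O: the target comes from the (R)-α-hydroxy enone coumarin and isovaleryl chloride. This is the last step and touches no bond at the stereocentre.
2. Key step: the (R)-carbinol, the ketone and the whole pyranone ring come from one flat, achiral 2-isopropenylbenzofuran carrying a (Z)-acrylate. Enantioselective epoxidation of the furan C2=C3 bond destroys the heteroaromatic ring and sets C-1′. Hydrolysis frees the ketone and the phenol, and the phenol lactonises.
3. The (Z)-acrylate comes from the 7-formylbenzofuran (Still–Gennari). The benzofuran comes from an o-iodophenol and isopropenylacetylene (Sonogashira/5-endo-dig).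
4. The iodosalicylaldehyde comes from bulk 2,4,5-trimethoxybenzaldehyde by chelation-controlled mono-demethylation and ortho-iodination.
5. Ring order: the benzene ring is bought, the furan ring is built in step 3, and in step 5 the furan ring is sacrificed and the pyranone ring closed in the same operation.

Assumption: the [C@H] of the given SMILES is (R) at C-1′ (priorities O > C=O > aryl > H). Compounds 1, 5, 8, 14 and the D-fructose-derived Shi ketone are bought.

## Route

Step 1
Reactants: 1 2,4,5-trimethoxybenzaldehyde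
Product: 3 2-hydroxy-4,5-dimethoxybenzaldehyde, via aryloxydichloroborane chelate 2 (not isolated)
Conditions: BCl3 (1.1 equiv), CH2Cl2, −10 °C → rt; then H2O
Reagents that add atoms: none
Why: Chelation-controlled Lewis-acid aryl methyl ether cleavage, in which BCl3 bridges the aldehyde oxygen and the ortho OMe in a six-membered chelate, so chloride removes only that methyl group and the 4- and 5-OMe groups stay.

Step 2
Reactants: 3 2-hydroxy-4,5-dimethoxybenzaldehyde
Product: 4 2-hydroxy-3-iodo-4,5-dimethoxybenzaldehyde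
Conditions: NIS (1.05 equiv), TFA (10 mol %), MeCN, 0 °C → rt, dark
Reagents that add atoms: N-iodosuccinimide, O=C1CCC(=O)N1I
Why: Electrophilic aromatic iodination (SEAr) goes to C-3 because it is the only free position ortho to the phenol (para is blocked by OMe) and is also ortho to the 4-OMe, whereas C-6 is meta to the OH and next to the deactivating CHO.

Step 3
Reactants: 4 2-hydroxy-3-iodo-4,5-dimethoxybenzaldehyde; 5 2-methylbut-1-en-3-yne
Product: 7 4,5-dimethoxy-2-(prop-1-en-2-yl)-1-benzofuran-7-carbaldehyde, via ortho-enynylphenol 6 (not isolated)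
Conditions: PdCl2(PPh3)2 (3 mol %), CuI (5 mol %), Et3N, DMF, sealed tube, rt → 60 °C
Reagents that add atoms: none
Why: Sonogashira coupling is followed in the same pot by metal-assisted 5-endo-dig addition of the acidic, aldehyde-activated phenol to the alkyne (domino benzofuran synthesis), a sequence long used to make 2-isopropenylbenzofurans from o-iodophenols.

Step 4
Reactants: 7 4,5-dimethoxy-2-(prop-1-en-2-yl)-1-benzofuran-7-carbaldehyde; 8 methyl bis(2,2,2-trifluoroethyl)phosphonoacetate
Product: 10 methyl (2Z)-3-[4,5-dimethoxy-2-(prop-1-en-2-yl)-1-benzofuran-7-yl]prop-2-enoate, via potassium phosphonoacetate carbanion 9 (not isolated)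
Conditions: KHMDS, 18-crown-6, THF, −78 °C
Reagents that add atoms: none
Why: In the Still–Gennari variant of the Horner–Wadsworth–Emmons olefination the electron-poor trifluoroethyl phosphonate collapses fast and irreversibly under dissociating K+/crown conditions to give the (Z)-cinnamate (typically >10:1 for aryl aldehydes), while the furan ring keeps the future lactone oxygen masked so nothing cyclises early.

Step 5
Reactants: 10 methyl (2Z)-3-[4,5-dimethoxy-2-(prop-1-en-2-yl)-1-benzofuran-7-yl]prop-2-enoate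
Product: 13 8-[(1R)-1-hydroxy-3-methyl-2-oxobut-3-en-1-yl]-6,7-dimethoxy-2H-chromen-2-one, via benzofuran 2,3-epoxide 11 (not isolated), via ring-opened phenol ketol 12 (not isolated)
Conditions: D-fructose-derived Shi ketone (30 mol %), Oxone (1.4 equiv), K2CO3, Bu4NHSO4 (cat.), MeCN–DMM / aq Na2B4O7–Na2EDTA buffer (pH ≈ 10.5), −10 → 0 °C, 2 h; then pH 6 phosphate, rt
Reagents that add atoms: potassium peroxymonosulfate (active oxidant of Oxone), [K+].[O-]S(=O)(=O)OO; water, O
Why: Proposed new method: the C2=C3 bond of a benzofuran is a weakly aromatic, trisubstituted cyclic enol ether, so the chiral dioxirane (spiro transition state, face fixed by the single olefinic H exactly as for 1-phenylcyclohexene, which gives the (R,R)-oxide with this ketone) should give the (2S,3R)-epoxide 11; this 2-aryloxy epoxide ionises at the acetal-type C2–O bond and leaves C3–O untouched, so the new stereocentre is kept as (R); water adds at C2, the hemiketal collapses to ketone plus phenoxide 12, and the phenoxide is consumed at once by the (Z)-ester to close the pyranone; chemoselectivity rests on the preference of this catalyst for electron-rich trisubstituted C=C over 1,1-disubstituted and acrylate C=C, and once the furan is open the isopropenyl group is a deactivated enone; the closest known reaction types are Shi epoxidation of enol ethers and enol esters to α-hydroxy ketones, regioselective Shi mono-epoxidation of conjugated dienes, dimethyldioxirane epoxidation of benzofurans and the spontaneous lactonisation of (Z)-o-hydroxycinnamates.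

Step 6
Reactants: 13 8-[(1R)-1-hydroxy-3-methyl-2-oxobut-3-en-1-yl]-6,7-dimethoxy-2H-chromen-2-one; 14 3-methylbutanoyl chloride
Product: 15 (1R)-1-(6,7-dimethoxy-2-oxo-2H-chromen-8-yl)-3-methyl-2-oxobut-3-en-1-yl 3-methylbutanoate
Conditions: 14 (1.5 equiv), pyridine (3 equiv), CH2Cl2, −10 → 0 °C
Reagents that add atoms: none
Why: O-acylation (nucleophilic acyl substitution) esterifies the only free OH without breaking a bond at the stereocentre, so (R) is retained, and pyridine (pKaH ≈ 5) at ≤0 °C is too weak a base to enolise the benzylic α-acyloxy ketone.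

## Compound list
1 | 2,4,5-trimethoxybenzaldehyde | COc1cc(OC)c(C=O)cc1OC | starting material
2 | (2-formyl-4,5-dimethoxyphenoxy)dichloroborane (B–O=CH chelate) | COc1cc(OB(Cl)Cl)c(C=O)cc1OC | intermediate
3 | 2-hydroxy-4,5-dimethoxybenzaldehyde | COc1cc(O)c(C=O)cc1OC | intermediate
4 | 2-hydroxy-3-iodo-4,5-dimethoxybenzaldehyde | COc1cc(C=O)c(O)c(I)c1OC | intermediate
5 | 2-methylbut-1-en-3-yne | C=C(C)C#C | starting material
6 | 2-hydroxy-4,5-dimethoxy-3-(3-methylbut-3-en-1-yn-1-yl)benzaldehyde | C=C(C)C#Cc1c(O)c(C=O)cc(OC)c1OC | intermediate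
7 | 4,5-dimethoxy-2-(prop-1-en-2-yl)-1-benzofuran-7-carbaldehyde | C=C(C)c1cc2c(OC)c(OC)cc(C=O)c2o1 | intermediate
8 | methyl bis(2,2,2-trifluoroethyl)phosphonoacetate | COC(=O)CP(=O)(OCC(F)(F)F)OCC(F)(F)F | starting material
9 | potassium salt of the carbanion of 8 | COC(=O)[CH-]P(=O)(OCC(F)(F)F)OCC(F)(F)F.[K+] | intermediate
10 | methyl (2Z)-3-[4,5-dimethoxy-2-(prop-1-en-2-yl)-1-benzofuran-7-yl]prop-2-enoate | COC(=O)/C=C\c1cc(OC)c(OC)c2cc(C(C)=C)oc12 | intermediate
11 | methyl (2Z)-3-[(2S,3R)-2,3-epoxy-4,5-dimethoxy-2-(prop-1-en-2-yl)-2,3-dihydro-1-benzofuran-7-yl]prop-2-enoate | C=C(C)[C@@]12O[C@@H]1c1c(O2)c(/C=C\C(=O)OC)cc(OC)c1OC | intermediate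
12 | methyl (2Z)-3-{2-hydroxy-3-[(1R)-1-hydroxy-3-methyl-2-oxobut-3-en-1-yl]-4,5-dimethoxyphenyl}prop-2-enoate | C=C(C)C(=O)[C@H](O)c1c(O)c(/C=C\C(=O)OC)cc(OC)c1OC | intermediate
13 | 8-[(1R)-1-hydroxy-3-methyl-2-oxobut-3-en-1-yl]-6,7-dimethoxy-2H-chromen-2-one | C=C(C)C(=O)[C@H](O)c1c(OC)c(OC)cc2ccc(=O)oc12 | intermediate
14 | 3-methylbutanoyl chloride (isovaleryl chloride) | CC(C)CC(=O)Cl | starting material
15 | (1R)-1-(6,7-dimethoxy-2-oxo-2H-chromen-8-yl)-3-methyl-2-oxobut-3-en-1-yl 3-methylbutanoate | C=C(C)C(=O)[C@H](OC(=O)CC(C)C)c1c(OC)c(OC)cc2ccc(=O)oc12 | target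

## Step count
Total steps: 6. Longest linear sequence: 6 (fully linear from 1; compounds 5, 8 and 14 are bought).

## Three steps most likely to fail

**Step 5 (highest risk).**
- Possible failures:
  - competing epoxidation of the isopropenyl group;
  - 1,2-hydride shift of epoxide 11 to the benzofuran-3-one;
  - loss of ee if 11 opens to the achiral o-quinone methide;
  - oxidative cleavage of the ketol by excess Oxone.
- The fallback takes the competing alkene out of the substrate. It sets out from 4 and comes back at 15.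
- Sonogashira coupling of 4 with 2-methylbut-3-yn-2-ol gives 2-hydroxy-3-(3-hydroxy-3-methylbut-1-yn-1-yl)-4,5-dimethoxybenzaldehyde F1. This cyclises in the pot to 2-(2-hydroxypropan-2-yl)-4,5-dimethoxy-1-benzofuran-7-carbaldehyde F2.
- Still–Gennari olefination with 8 (through 9, one extra equivalent of base for the free OH) gives methyl (2Z)-3-[2-(2-hydroxypropan-2-yl)-4,5-dimethoxy-1-benzofuran-7-yl]prop-2-enoate F3.
- The same Shi conditions now meet only one electron-rich C=C. They give the (2R,3R)-epoxide F4, then the ring-opened phenol F5, and after lactonisation 8-[(1R)-1,3-dihydroxy-3-methyl-2-oxobutyl]-6,7-dimethoxy-2H-chromen-2-one F6.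
- Compound 14 with pyridine acylates only the secondary OH. This gives (1R)-1-(6,7-dimethoxy-2-oxo-2H-chromen-8-yl)-3-hydroxy-3-methyl-2-oxobutyl 3-methylbutanoate F7.
- Neutral syn-dehydration of the tertiary carbinol with the Burgess reagent (toluene, 50 °C) unveils the isopropenyl ketone 15, because only the methyl groups carry β-hydrogens.

**Step 2.**
- Possible failures: C-3 is flanked on both sides, and the ipso position carrying CHO is ortho to OH and para to OMe. Sluggish iodination or iododeformylation could therefore intervene.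
- The fallback replaces SEAr by directed ortho-metalation before the demethylation. It sets out from 1 and comes back at 4.
- HC(OMe)3 with cat. TsOH in MeOH gives 1-(dimethoxymethyl)-2,4,5-trimethoxybenzene F8.
- n-BuLi/TMEDA in THF at 0 °C removes the proton between the two methoxy groups and gives 3-lithio-1-(dimethoxymethyl)-2,4,5-trimethoxybenzene F9.
- Iodine gives 1-(dimethoxymethyl)-3-iodo-2,4,5-trimethoxybenzene F10, and dilute HCl in the work-up gives 3-iodo-2,4,5-trimethoxybenzaldehyde F11.
- BCl3 then cleaves the OMe ortho to the aldehyde through (6-formyl-2-iodo-3,4-dimethoxyphenoxy)dichloroborane F12 to deliver 4.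

**Step 6.**
- Possible failures: the carbinol is hindered by two ortho substituents, and both 13 and 15 carry an acidic benzylic α-keto hydrogen. Slow acylation with partial racemisation is therefore possible.
- The fallback forms the ester with inversion under base-free redox-condensation conditions. It sets out from 10 and comes back at 15.
- Step 5 is run with the enantiomeric (L-sorbose-derived) Shi ketone. It gives the (2R,3S)-epoxide F13, the (S)-configured ring-opened phenol F14 and 8-[(1S)-1-hydroxy-3-methyl-2-oxobut-3-en-1-yl]-6,7-dimethoxy-2H-chromen-2-one F15.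
- Mitsunobu esterification of F15 with 3-methylbutanoic acid (PPh3, DIAD, toluene, 0 °C) displaces the activated oxygen by SN2 at the α-keto carbon and gives (R)-15.

## Further compounds
F1 | step 5 | 2-hydroxy-3-(3-hydroxy-3-methylbut-1-yn-1-yl)-4,5-dimethoxybenzaldehyde | CC(C)(O)C#Cc1c(O)c(C=O)cc(OC)c1OC
F2 | step 5 | 2-(2-hydroxypropan-2-yl)-4,5-dimethoxy-1-benzofuran-7-carbaldehyde | CC(C)(O)c1cc2c(OC)c(OC)cc(C=O)c2o1
F3 | step 5 | methyl (2Z)-3-[2-(2-hydroxypropan-2-yl)-4,5-dimethoxy-1-benzofuran-7-yl]prop-2-enoate | COC(=O)/C=C\c1cc(OC)c(OC)c2cc(C(C)(C)O)oc12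
F4 | step 5 | methyl (2Z)-3-[(2R,3R)-2,3-epoxy-2-(2-hydroxypropan-2-yl)-4,5-dimethoxy-2,3-dihydro-1-benzofuran-7-yl]prop-2-enoate | CC(C)(O)[C@@]12O[C@@H]1c1c(O2)c(/C=C\C(=O)OC)cc(OC)c1OC
F5 | step 5 | methyl (2Z)-3-{3-[(1R)-1,3-dihydroxy-3-methyl-2-oxobutyl]-2-hydroxy-4,5-dimethoxyphenyl}prop-2-enoate | CC(C)(O)C(=O)[C@H](O)c1c(O)c(/C=C\C(=O)OC)cc(OC)c1OC
F6 | step 5 | 8-[(1R)-1,3-dihydroxy-3-methyl-2-oxobutyl]-6,7-dimethoxy-2H-chromen-2-one | CC(C)(O)C(=O)[C@H](O)c1c(OC)c(OC)cc2ccc(=O)oc12
F7 | step 5 | (1R)-1-(6,7-dimethoxy-2-oxo-2H-chromen-8-yl)-3-hydroxy-3-methyl-2-oxobutyl 3-methylbutanoate | CC(C)(O)C(=O)[C@H](OC(=O)CC(C)C)c1c(OC)c(OC)cc2ccc(=O)oc12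
F8 | step 2 | 1-(dimethoxymethyl)-2,4,5-trimethoxybenzene | COC(OC)c1cc(OC)c(OC)cc1OC
F9 | step 2 | 3-lithio-1-(dimethoxymethyl)-2,4,5-trimethoxybenzene | [Li]c1c(OC)c(C(OC)OC)cc(OC)c1OC
F10 | step 2 | 1-(dimethoxymethyl)-3-iodo-2,4,5-trimethoxybenzene | COC(OC)c1cc(OC)c(OC)c(I)c1OC
F11 | step 2 | 3-iodo-2,4,5-trimethoxybenzaldehyde | COc1cc(C=O)c(OC)c(I)c1OC
F12 | step 2 | (6-formyl-2-iodo-3,4-dimethoxyphenoxy)dichloroborane | COc1cc(C=O)c(OB(Cl)Cl)c(I)c1OC
F13 | step 6 | methyl (2Z)-3-[(2R,3S)-2,3-epoxy-4,5-dimethoxy-2-(prop-1-en-2-yl)-2,3-dihydro-1-benzofuran-7-yl]prop-2-enoate | C=C(C)[C@]12O[C@H]1c1c(O2)c(/C=C\C(=O)OC)cc(OC)c1OC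
F14 | step 6 | methyl (2Z)-3-{2-hydroxy-3-[(1S)-1-hydroxy-3-methyl-2-oxobut-3-en-1-yl]-4,5-dimethoxyphenyl}prop-2-enoate | C=C(C)C(=O)[C@@H](O)c1c(O)c(/C=C\C(=O)OC)cc(OC)c1OC
F15 | step 6 | 8-[(1S)-1-hydroxy-3-methyl-2-oxobut-3-en-1-yl]-6,7-dimethoxy-2H-chromen-2-one | C=C(C)C(=O)[C@@H](O)c1c(OC)c(OC)cc2ccc(=O)oc12
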